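**Plan**

- Ring labels: ring A is the benzene ring of the benzofuran, ring B the furan, ring C the pendant arene (C1′–C6′), ring D the dihydropyran fused at C5′–C6′.
- Cuts: the silyl-masked C4 hydroxyl; ring B at C3a–C3 and O1–C2 (iodophenol plus arylalkyne); ring D at its C6′–CH2 bond together with the C2′–CH2 bond of the prenyl group (both traced back to O-bound C5 units on O5′ and O3′); the C7–CH bond of the side chain on ring A.
- Enabling feature: C2′ and C6′ of ring C each lie ortho to an oxygen (O3′, O5′), ortho to the acceptor-bearing C1′ and para to the other oxygen. An aryl–O–C(CH3)2–C≡CH unit on O5′ and an aryl–O–C(CH3)2–CH=CH2 unit on O3′ are therefore retrons of two [3,3] shifts; the propargyl one continues by [1,5]-hydrogen shift and oxa-6π closure to ring D.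
- Forward: 3,5-dihydroxybenzaldehyde → mixed propargyl/allyl bis-ether → one-flask double sigmatropic cascade (ring D as chromene, plus the prenyl group) → selective hydrogenation → alkyne. Phloroglucinol → ortho-lithiation/epoxide opening → ketone → methylenation → iodoresorcinol. Sonogashira coupling–cycloisomerization builds ring B last, then desilylation.
- Stereochemistry: the single stereocentre comes from (2S,3S)-2,3-dimethyloxirane by SN2 inversion at the attacked carbon; the second carbinol centre is erased by oxidation and a non-basic methylenation keeps the α-aryl centre.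

Key step: step 3

Assumption: (2S,3S)-2,3-dimethyloxirane and tert-butyl 2-methylbut-3-en-2-yl carbonate are taken as purchasable; primed locants refer to ring C of the target.

**Step 1**
Reactants: 1 3,5-dihydroxybenzaldehyde; 2 3-chloro-3-methylbut-1-yne
Product: 3 3-hydroxy-5-[(2-methylbut-3-yn-2-yl)oxy]benzaldehyde
Conditions: 1 (3 equiv), 2 (1 equiv), CuCl2·2H2O (cat.), DBU, MeCN, 0 °C; unreacted 1 recovered
Reagents that add atoms: none
Why: Copper-catalysed O-propargylation of a phenoxide with a tertiary propargylic chloride (via a copper acetylide-derived propargyl cation equivalent) is the standard route to aryl 1,1-dimethylpropargyl ethers, and the excess of the symmetric diol should hold the reaction at the mono-ether while the aldehyde is untouched.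

**Step 2**
Reactants: 3 3-hydroxy-5-[(2-methylbut-3-yn-2-yl)oxy]benzaldehyde; 4 tert-butyl 2-methylbut-3-en-2-yl carbonate
Product: 5 3-[(2-methylbut-3-en-2-yl)oxy]-5-[(2-methylbut-3-yn-2-yl)oxy]benzaldehyde
Conditions: Pd(PPh3)4 (2 mol%), THF, 0 °C to rt; product kept cold and used directly
Reagents that add atoms: none
Why: Decarboxylative Tsuji–Trost O-allylation, in which the zerovalent palladium catalyst ionizes the tertiary allylic carbonate and the phenoxide attacks the more substituted terminus of the 1,1-dimethylallyl complex under kinetic control, should give the tertiary (reverse-prenyl) aryl ether without touching the propargyl ether.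

**Step 3**
Reactants: 5 3-[(2-methylbut-3-en-2-yl)oxy]-5-[(2-methylbut-3-yn-2-yl)oxy]benzaldehyde
Product: 9 7-hydroxy-2,2-dimethyl-6-(3-methylbut-2-en-1-yl)-2H-chromene-5-carbaldehyde, via prenylphenol propargyl ether 6 (not isolated), via allenylphenol 7 (not isolated), via ortho-quinone methide 8 (not isolated)
Conditions: PhNEt2 (degassed), 120 °C, then 185 °C
Reagents that add atoms: none
Why: On staged heating the tertiary allyl ether on O3′ first undergoes an aromatic Claisen [3,3] shift to C2′ (dienone, then tautomerization to 6), then the propargyl ether on O5′ undergoes the [3,3] shift that forms the C6′–C bond (C4a–C4 of ring D) and enolizes to allenylphenol 7, a [1,5]-hydrogen shift gives the 1-oxatriene 8, and oxa-6π electrocyclization re-forms the O–C(CH3)2 bond. The closest known reaction types are the thermal conversion of aryl 1,1-dimethylpropargyl ethers into 2,2-dimethyl-2H-chromenes and the Claisen rearrangement of aryl 1,1-dimethylallyl ethers into ortho-prenylphenols, run here in one flask because their barriers differ. Ring D closes as a six-membered ring by a thermal disrotatory six-electron electrocyclization of the (Z)-oxatriene, the net result being a 6-endo closure through the new C6′–C bond. No stereocentre is formed. The step needs both migrations to go to the carbons that flank C1′ (C2′ and C6′) and not to C4′ between the two oxygens, which is what the meta-substituent rule of the aromatic Claisen rearrangement predicts, since C2′ and C6′ are each ortho to the formyl-bearing acceptor carbon and para to the other oxygen donor whereas C4′ is ortho to that donor and para to the acceptor. The basic amine solvent should suppress acid-catalysed loss of isoprene from the tertiary ether and cyclization of the prenylphenol onto its own hydroxyl.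

**Step 4**
Reactants: 9 7-hydroxy-2,2-dimethyl-6-(3-methylbut-2-en-1-yl)-2H-chromene-5-carbaldehyde
Product: 10 7-hydroxy-2,2-dimethyl-6-(3-methylbut-2-en-1-yl)-3,4-dihydro-2H-chromene-5-carbaldehyde
Conditions: H2 (1 atm), RhCl(PPh3)3 (5 mol%), PhMe–EtOH, rt
Reagents that add atoms: none
Why: Homogeneous hydrogenation with RhCl(PPh3)3 is governed by alkene substitution, so the cis-disubstituted styrenic C3=C4 bond of ring D should be saturated while the trisubstituted prenyl alkene and the aryl aldehyde are left, which removes the extra unsaturation that the ring-closing cascade required.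

**Step 5**
Reactants: 10 7-hydroxy-2,2-dimethyl-6-(3-methylbut-2-en-1-yl)-3,4-dihydro-2H-chromene-5-carbaldehyde
Product: 11 5-ethynyl-2,2-dimethyl-6-(3-methylbut-2-en-1-yl)-3,4-dihydro-2H-chromen-7-ol
Conditions: dimethyl (1-diazo-2-oxopropyl)phosphonate, K2CO3 (3 equiv), MeOH, rt
Reagents that add atoms: dimethyl (1-diazo-2-oxopropyl)phosphonate, COP(=O)(OC)C(=[N+]=[N-])C(C)=O
Why: Ohira–Bestmann (Seyferth–Gilbert) homologation, in which the diazophosphonate anion adds to the aldehyde, cycloelimination and loss of N2 give an alkylidene carbene and a 1,2-hydrogen shift gives the terminal alkyne, is mild enough for the free phenol and the prenyl group.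

**Step 6**
Reactants: 12 benzene-1,3,5-triol (phloroglucinol)
Product: 13 3,5-bis(methoxymethoxy)phenol
Conditions: MOMCl (2.0 equiv), i-Pr2NEt, DMF, 0 °C to rt
Reagents that add atoms: chloromethyl methyl ether, COCCl
Why: Williamson-type O-alkylation of phloroglucinol with two equivalents of the chloromethyl ether should give the bis-acetal as the main component of a statistical mixture, from which mono- and tris-ethers are separated.

**Step 7**
Reactants: 13 3,5-bis(methoxymethoxy)phenol
Product: 14 [3,5-bis(methoxymethoxy)phenoxy]tri(propan-2-yl)silane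
Conditions: TIPSCl, imidazole, DMF, rt
Reagents that add atoms: chlorotri(propan-2-yl)silane, CC(C)[Si](Cl)(C(C)C)C(C)C
Why: Standard silylation of the remaining phenol installs a bulky, lithiation-stable and fluoride-labile group on the oxygen that must stay masked until ring B is closed.

**Step 8**
Reactants: 14 [3,5-bis(methoxymethoxy)phenoxy]tri(propan-2-yl)silane; 15 (2S,3S)-2,3-dimethyloxirane
Product: 17 (2S,3S)-3-[2,6-bis(methoxymethoxy)-4-{[tri(propan-2-yl)silyl]oxy}phenyl]butan-2-ol, via aryllithium 16 (not isolated)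
Conditions: n-BuLi, THF, 0 °C; then 15, BF3·OEt2, −78 °C
Reagents that add atoms: none
Why: Directed ortho-metalation occurs at the carbon flanked by the two methoxymethoxy groups, and BF3-assisted SN2 opening of the C2-symmetric trans-epoxide by the aryllithium proceeds with inversion at the attacked carbon, which sets the benzylic stereocentre as S (the same spatial arrangement is R in the target, where the neighbouring carbon has lost its oxygen and its CIP priority).

**Step 9**
Reactants: 17 (2S,3S)-3-[2,6-bis(methoxymethoxy)-4-{[tri(propan-2-yl)silyl]oxy}phenyl]butan-2-ol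
Product: 18 (2S,3S)-3-[3-iodo-2,6-bis(methoxymethoxy)-4-{[tri(propan-2-yl)silyl]oxy}phenyl]butan-2-ol
Conditions: NIS (1.0 equiv), MeCN, 0 °C, dark
Reagents that add atoms: N-iodosuccinimide, O=C1CCC(=O)N1I
Why: Electrophilic aromatic iodination of the trioxygenated ring should be fast at either of the two equivalent free ring positions, and it is placed before the alkene exists so that iodoetherification cannot compete.

**Step 10**
Reactants: 18 (2S,3S)-3-[3-iodo-2,6-bis(methoxymethoxy)-4-{[tri(propan-2-yl)silyl]oxy}phenyl]butan-2-ol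
Product: 19 (3S)-3-[3-iodo-2,6-bis(methoxymethoxy)-4-{[tri(propan-2-yl)silyl]oxy}phenyl]butan-2-one
Conditions: Dess–Martin periodinane, NaHCO3, CH2Cl2, 0 °C to rt
Reagents that add atoms: none
Why: Dess–Martin oxidation under buffered, non-basic conditions converts the secondary alcohol into the methyl ketone, erasing the carbinol stereocentre while the α-aryl stereocentre, whose enolization is disfavoured by the twisted di-ortho-substituted arene, should be kept.

**Step 11**
Reactants: 19 (3S)-3-[3-iodo-2,6-bis(methoxymethoxy)-4-{[tri(propan-2-yl)silyl]oxy}phenyl]butan-2-one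
Product: 20 {2-iodo-3,5-bis(methoxymethoxy)-4-[(2R)-3-methylbut-3-en-2-yl]phenoxy}tri(propan-2-yl)silane
Conditions: Cp2Ti(μ-Cl)(μ-CH2)AlMe2, pyridine (cat.), THF–PhMe, −40 to 0 °C
Reagents that add atoms: Tebbe reagent Cp2Ti(μ-Cl)(μ-CH2)AlMe2, C=[Ti](C1C=CC=C1)C1C=CC=C1.C[Al](C)Cl
Why: Tebbe methylenation proceeds through a titanium methylidene [2+2] cycloaddition–cycloreversion and is not basic, so the enolizable α-aryl ketone should become the 1,1-disubstituted alkene without racemization, with the aryl iodide, acetals and silyl ether tolerated.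

**Step 12**
Reactants: 20 {2-iodo-3,5-bis(methoxymethoxy)-4-[(2R)-3-methylbut-3-en-2-yl]phenoxy}tri(propan-2-yl)silane
Product: 22 4-iodo-2-[(2R)-3-methylbut-3-en-2-yl]-5-{[tri(propan-2-yl)silyl]oxy}benzene-1,3-diol, via bis(trimethylsilyl) ether 21 (not isolated)
Conditions: TMSOTf, 2,2′-bipyridyl, CH2Cl2, 0 °C; then H2O
Reagents that add atoms: none
Why: Silyl triflate–bipyridyl cleavage of aryl methoxymethyl ethers passes through pyridinium acetal salts and aryl trimethylsilyl ethers that hydrolyse on work-up, a near-neutral acetal cleavage that should spare the TIPS ether and not protonate the alkene next to the new ortho-hydroxyl groups.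

**Step 13**
Reactants: 11 5-ethynyl-2,2-dimethyl-6-(3-methylbut-2-en-1-yl)-3,4-dihydro-2H-chromen-7-ol; 22 4-iodo-2-[(2R)-3-methylbut-3-en-2-yl]-5-{[tri(propan-2-yl)silyl]oxy}benzene-1,3-diol
Product: 24 2-[7-hydroxy-2,2-dimethyl-6-(3-methylbut-2-en-1-yl)-3,4-dihydro-2H-chromen-5-yl]-7-[(2R)-3-methylbut-3-en-2-yl]-4-{[tri(propan-2-yl)silyl]oxy}-1-benzofuran-6-ol, via alkynylphenol 23 (not isolated)
Conditions: PdCl2(PPh3)2 (5 mol%), CuI (10 mol%), Et3N, DMF, degassed, 60 °C then 90 °C
Reagents that add atoms: none
Why: Sonogashira coupling of the aryl iodide with the terminal alkyne, followed in the same flask by copper/palladium-assisted 5-endo-dig hydroalkoxylation of the ortho-alkynylphenol, builds ring B, and only the hydroxyl lying between the alkyne and the side chain can close because the other ortho oxygen is silylated, which fixes the side chain at C7.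

**Step 14**
Reactants: 24 2-[7-hydroxy-2,2-dimethyl-6-(3-methylbut-2-en-1-yl)-3,4-dihydro-2H-chromen-5-yl]-7-[(2R)-3-methylbut-3-en-2-yl]-4-{[tri(propan-2-yl)silyl]oxy}-1-benzofuran-6-ol
Product: 25 2-[7-hydroxy-2,2-dimethyl-6-(3-methylbut-2-en-1-yl)-3,4-dihydro-2H-chromen-5-yl]-7-[(2R)-3-methylbut-3-en-2-yl]-1-benzofuran-4,6-diol
Conditions: TBAF, AcOH, THF, degassed, 0 °C
Reagents that add atoms: none
Why: Buffered fluoride cleavage of the aryl silyl ether should liberate the C4 hydroxyl under conditions that leave both alkenes, the stereocentre and the electron-rich benzofuran untouched.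

**Compound list**

1 | 3,5-dihydroxybenzaldehyde | O=Cc1cc(O)cc(O)c1 | starting material
2 | 3-chloro-3-methylbut-1-yne | C#CC(C)(C)Cl | starting material
3 | 3-hydroxy-5-[(2-methylbut-3-yn-2-yl)oxy]benzaldehyde | O=Cc1cc(O)cc(OC(C)(C)C#C)c1 | intermediate
4 | tert-butyl 2-methylbut-3-en-2-yl carbonate | C=CC(C)(C)OC(=O)OC(C)(C)C | starting material
5 | 3-[(2-methylbut-3-en-2-yl)oxy]-5-[(2-methylbut-3-yn-2-yl)oxy]benzaldehyde | O=Cc1cc(OC(C)(C)C=C)cc(OC(C)(C)C#C)c1 | intermediate
6 | 3-hydroxy-2-(3-methylbut-2-en-1-yl)-5-[(2-methylbut-3-yn-2-yl)oxy]benzaldehyde | O=Cc1cc(OC(C)(C)C#C)cc(O)c1CC=C(C)C | intermediate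
7 | 3,5-dihydroxy-2-(3-methylbuta-1,2-dien-1-yl)-6-(3-methylbut-2-en-1-yl)benzaldehyde | O=Cc1c(CC=C(C)C)c(O)cc(O)c1C=C=C(C)C | intermediate
8 | (6Z)-3-hydroxy-2-(3-methylbut-2-en-1-yl)-6-(3-methylbut-2-en-1-ylidene)-5-oxocyclohexa-1,3-diene-1-carbaldehyde | O=C1C=C(O)C(CC=C(C)C)=C(C=O)/C1=C/C=C(C)C | intermediate
9 | 7-hydroxy-2,2-dimethyl-6-(3-methylbut-2-en-1-yl)-2H-chromene-5-carbaldehyde | O=Cc1c(CC=C(C)C)c(O)cc2c1C=CC(C)(C)O2 | intermediate
10 | 7-hydroxy-2,2-dimethyl-6-(3-methylbut-2-en-1-yl)-3,4-dihydro-2H-chromene-5-carbaldehyde | O=Cc1c(CC=C(C)C)c(O)cc2c1CCC(C)(C)O2 | intermediate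
11 | 5-ethynyl-2,2-dimethyl-6-(3-methylbut-2-en-1-yl)-3,4-dihydro-2H-chromen-7-ol | C#Cc1c(CC=C(C)C)c(O)cc2c1CCC(C)(C)O2 | intermediate
12 | benzene-1,3,5-triol (phloroglucinol) | Oc1cc(O)cc(O)c1 | starting material
13 | 3,5-bis(methoxymethoxy)phenol | COCOc1cc(O)cc(OCOC)c1 | intermediate
14 | [3,5-bis(methoxymethoxy)phenoxy]tri(propan-2-yl)silane | COCOc1cc(OCOC)cc(O[Si](C(C)C)(C(C)C)C(C)C)c1 | intermediate
15 | (2S,3S)-2,3-dimethyloxirane | C[C@@H]1O[C@H]1C | starting material
16 | [2,6-bis(methoxymethoxy)-4-{[tri(propan-2-yl)silyl]oxy}phenyl]lithium | [Li]c1c(OCOC)cc(O[Si](C(C)C)(C(C)C)C(C)C)cc1OCOC | intermediate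
17 | (2S,3S)-3-[2,6-bis(methoxymethoxy)-4-{[tri(propan-2-yl)silyl]oxy}phenyl]butan-2-ol | C[C@H](O)[C@@H](C)c1c(OCOC)cc(O[Si](C(C)C)(C(C)C)C(C)C)cc1OCOC | intermediate
18 | (2S,3S)-3-[3-iodo-2,6-bis(methoxymethoxy)-4-{[tri(propan-2-yl)silyl]oxy}phenyl]butan-2-ol | C[C@H](O)[C@@H](C)c1c(OCOC)cc(O[Si](C(C)C)(C(C)C)C(C)C)c(I)c1OCOC | intermediate
19 | (3S)-3-[3-iodo-2,6-bis(methoxymethoxy)-4-{[tri(propan-2-yl)silyl]oxy}phenyl]butan-2-one | CC(=O)[C@@H](C)c1c(OCOC)cc(O[Si](C(C)C)(C(C)C)C(C)C)c(I)c1OCOC | intermediate
20 | {2-iodo-3,5-bis(methoxymethoxy)-4-[(2R)-3-methylbut-3-en-2-yl]phenoxy}tri(propan-2-yl)silane | C=C(C)[C@@H](C)c1c(OCOC)cc(O[Si](C(C)C)(C(C)C)C(C)C)c(I)c1OCOC | intermediate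
21 | {2-iodo-4-[(2R)-3-methylbut-3-en-2-yl]-3,5-bis[(trimethylsilyl)oxy]phenoxy}tri(propan-2-yl)silane | C=C(C)[C@@H](C)c1c(O[Si](C)(C)C)cc(O[Si](C(C)C)(C(C)C)C(C)C)c(I)c1O[Si](C)(C)C | intermediate
22 | 4-iodo-2-[(2R)-3-methylbut-3-en-2-yl]-5-{[tri(propan-2-yl)silyl]oxy}benzene-1,3-diol | C=C(C)[C@@H](C)c1c(O)cc(O[Si](C(C)C)(C(C)C)C(C)C)c(I)c1O | intermediate
23 | 4-{[7-hydroxy-2,2-dimethyl-6-(3-methylbut-2-en-1-yl)-3,4-dihydro-2H-chromen-5-yl]ethynyl}-2-[(2R)-3-methylbut-3-en-2-yl]-5-{[tri(propan-2-yl)silyl]oxy}benzene-1,3-diol | C=C(C)[C@@H](C)c1c(O)cc(O[Si](C(C)C)(C(C)C)C(C)C)c(C#Cc2c(CC=C(C)C)c(O)cc3c2CCC(C)(C)O3)c1O | intermediate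
24 | 2-[7-hydroxy-2,2-dimethyl-6-(3-methylbut-2-en-1-yl)-3,4-dihydro-2H-chromen-5-yl]-7-[(2R)-3-methylbut-3-en-2-yl]-4-{[tri(propan-2-yl)silyl]oxy}-1-benzofuran-6-ol | C=C(C)[C@@H](C)c1c(O)cc(O[Si](C(C)C)(C(C)C)C(C)C)c2cc(-c3c(CC=C(C)C)c(O)cc4c3CCC(C)(C)O4)oc12 | intermediate
25 | 2-[7-hydroxy-2,2-dimethyl-6-(3-methylbut-2-en-1-yl)-3,4-dihydro-2H-chromen-5-yl]-7-[(2R)-3-methylbut-3-en-2-yl]-1-benzofuran-4,6-diol | C=C(C)[C@@H](C)c1c(O)cc(O)c2cc(-c3c(CC=C(C)C)c(O)cc4c3CCC(C)(C)O4)oc12 | target

**Step count and risks**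

Total step count: 14 (steps 1–5 for the ring C/D alkyne, steps 6–12 for the ring A iodophenol, steps 13–14 for union and unmasking).
Longest linear sequence: 9 steps (12 to 25 through steps 6–14).

The three steps most likely to fail:

Step 3. The two rearrangements may interfere in one flask: loss of isoprene from the tertiary allyl ether before it migrates, leakage of either shift to C4′, or thermal wear of the prenylphenol at the temperature of the propargyl stage. The fallback separates the events and sets out from 3. Heating 3 alone (PhNEt2, 185 °C) should give 7-hydroxy-2,2-dimethyl-2H-chromene-5-carbaldehyde F1 by the same propargyl Claisen–electrocyclization sequence. Hydrogenation over Pd/C (H2, EtOAc, rt), now with no other alkene present, should give 7-hydroxy-2,2-dimethyl-3,4-dihydro-2H-chromene-5-carbaldehyde F2. O-allylation with 4 and Pd(PPh3)4 should give 2,2-dimethyl-7-[(2-methylbut-3-en-2-yl)oxy]-3,4-dihydro-2H-chromene-5-carbaldehyde F3. Its Claisen rearrangement at about 120 °C (or with Eu(fod)3 at lower temperature) should place the prenyl group on C6 and come back to the route at 10.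

Step 4. Discrimination between the hindered chromene alkene (next to the quaternary carbon) and the prenyl alkene may be poor, or the aldehyde may deactivate the rhodium catalyst by decarbonylation. The fallback avoids the chromene oxidation level and sets out from 1. Double O-allylation with 4 (2.2 equiv, Pd(PPh3)4, THF, 0 °C) should give 3,5-bis[(2-methylbut-3-en-2-yl)oxy]benzaldehyde F4. Double aromatic Claisen rearrangement (PhNEt2, 120 °C) should give 3,5-dihydroxy-2,6-bis(3-methylbut-2-en-1-yl)benzaldehyde F5. Acid-catalysed hydroalkoxylation of one of its two equivalent ortho-prenylphenol units (Amberlyst-15, CH2Cl2, 0 °C, stopped at partial conversion, with recovered F5 recycled) closes ring D directly at the chromane level and comes back to the route at 10.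

Step 8. The hindered di-ortho-substituted aryllithium may fail to attack the secondary epoxide carbon, so that BF3-induced rearrangement of the epoxide or proton transfer takes over. The fallback forms the same bond by allylic substitution and sets out from 14. Lithiation as in step 8 and transmetalation with MgBr2·OEt2 should give [2,6-bis(methoxymethoxy)-4-{[tri(propan-2-yl)silyl]oxy}phenyl]magnesium bromide F6. Copper-catalysed enantioselective SN2′ allylic arylation of (E)-1-bromo-2-methylbut-2-ene (CuBr·SMe2, chiral phosphoramidite ligand, CH2Cl2, −78 °C) should give {3,5-bis(methoxymethoxy)-4-[(2R)-3-methylbut-3-en-2-yl]phenoxy}tri(propan-2-yl)silane F7, with the stereocentre set by the ligand. Iodination with N-iodosuccinimide (MeCN, −20 °C) comes back to the route at 20.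

**Further compounds**

F1 | step 3 | 7-hydroxy-2,2-dimethyl-2H-chromene-5-carbaldehyde | O=Cc1cc(O)cc2c1C=CC(C)(C)O2
F2 | step 3 | 7-hydroxy-2,2-dimethyl-3,4-dihydro-2H-chromene-5-carbaldehyde | O=Cc1cc(O)cc2c1CCC(C)(C)O2
F3 | step 3 | 2,2-dimethyl-7-[(2-methylbut-3-en-2-yl)oxy]-3,4-dihydro-2H-chromene-5-carbaldehyde | O=Cc1cc(OC(C)(C)C=C)cc2c1CCC(C)(C)O2
F4 | step 4 | 3,5-bis[(2-methylbut-3-en-2-yl)oxy]benzaldehyde | O=Cc1cc(OC(C)(C)C=C)cc(OC(C)(C)C=C)c1
F5 | step 4 | 3,5-dihydroxy-2,6-bis(3-methylbut-2-en-1-yl)benzaldehyde | O=Cc1c(CC=C(C)C)c(O)cc(O)c1CC=C(C)C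
F6 | step 8 | [2,6-bis(methoxymethoxy)-4-{[tri(propan-2-yl)silyl]oxy}phenyl]magnesium bromide | Br[Mg]c1c(OCOC)cc(O[Si](C(C)C)(C(C)C)C(C)C)cc1OCOC
F7 | step 8 | {3,5-bis(methoxymethoxy)-4-[(2R)-3-methylbut-3-en-2-yl]phenoxy}tri(propan-2-yl)silane | C=C(C)[C@@H](C)c1c(OCOC)cc(O[Si](C(C)C)(C(C)C)C(C)C)cc1OCOC
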